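**Strategy.** Everything rests on disconnecting the cyclohexane ring between indole C2 and the gem-dimethyl carbon, together with the neighbouring bond that closes the piperidine ring. The key step, an oxidative radical bicyclisation with Mn(OAc)3, exploits two features of that ring: its nitrogen-bearing quaternary carbon is a latent malonyl radical, and its CMe2 carbon is the tertiary terminus of a prenyl group lying next to nucleophilic indole C2. In one operation the malonyl radical closes the piperidinone, the resulting tertiary radical closes the cyclohexane at C2, and two stereocentres are relayed from a D-prolinol-derived centre. The precursor is an acyclic 3-indolylmethyl malonamate of (R)-2-prenylpyrrolidine, whose ester later becomes the carbamate nitrogen.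

Key step: step 6

Remarks on the chemistry:
- Locants used below. Indolizidine unit: N4, C5 (carbonyl, later CH2), C6 (quaternary carbon that ends up bearing the carbamate nitrogen), C7 (ring-fusion CH bearing CMe2), C8, C8a (pyrrolidine CH). Indole: N1, C2, C3.
- Assumption: compounds 1, 3, 6 and 8 are commercial.
- The C5 carbonyl and the ester on C6 are temporary activating groups; the ester is converted to nitrogen in step 8 and the carbonyl is removed in step 9.
- In the target, the carbamate nitrogen on C6 is axial and anti to H7, H7 and H8a are cis, and the C3–O bond is syn to that nitrogen; the route is built to deliver this arrangement.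

**Route**

Step 1
Reactants: 1 tert-butyl (2R)-2-(hydroxymethyl)pyrrolidine-1-carboxylate (N-Boc-D-prolinol)
Product: 2 tert-butyl (2R)-2-(iodomethyl)pyrrolidine-1-carboxylate
Conditions: I2, PPh3, imidazole, CH2Cl2, 0 °C to rt
Reagents that add atoms: iodine, II
Why: Appel iodination converts the primary alcohol to the iodide by SN2 displacement of the alkoxyphosphonium ion and leaves the pyrrolidine stereocentre untouched.

Step 2
Reactants: 2 tert-butyl (2R)-2-(iodomethyl)pyrrolidine-1-carboxylate; 3 (2-methylprop-1-en-1-yl)magnesium bromide
Product: 4 tert-butyl (2R)-2-(3-methylbut-2-en-1-yl)pyrrolidine-1-carboxylate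
Conditions: CuI (0.2 equiv), THF, −30 °C to 0 °C
Reagents that add atoms: none
Why: Copper-catalysed cross-coupling of the alkenyl Grignard reagent with the primary iodide should install the prenyl chain at low temperature, where the carbamate neither cyclises onto the iodide nor is attacked.

Step 3
Reactants: 4 tert-butyl (2R)-2-(3-methylbut-2-en-1-yl)pyrrolidine-1-carboxylate
Product: 5 (2R)-2-(3-methylbut-2-en-1-yl)pyrrolidine
Conditions: TFA, CH2Cl2, 0 °C; then aq. NaOH
Reagents that add atoms: none
Why: Acidolysis of the tert-butyl carbamate releases isobutene and CO2, and the trisubstituted alkene should survive the short exposure to cold TFA.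

Step 4
Reactants: 5 (2R)-2-(3-methylbut-2-en-1-yl)pyrrolidine; 6 3-(benzyloxy)-3-oxopropanoic acid (monobenzyl malonate)
Product: 7 benzyl 3-[(2R)-2-(3-methylbut-2-en-1-yl)pyrrolidin-1-yl]-3-oxopropanoate
Conditions: DCC, HOBt (cat.), CH2Cl2, 0 °C to rt
Reagents that add atoms: none
Why: Carbodiimide-mediated amide coupling of the secondary amine with the malonic half ester should give the tertiary malonamate without touching the alkene.

Step 5
Reactants: 7 benzyl 3-[(2R)-2-(3-methylbut-2-en-1-yl)pyrrolidin-1-yl]-3-oxopropanoate; 8 gramine
Product: 9 benzyl 2-(1H-indol-3-ylmethyl)-3-[(2R)-2-(3-methylbut-2-en-1-yl)pyrrolidin-1-yl]-3-oxopropanoate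
Conditions: n-Bu3P (0.3 equiv), MeCN, 80 °C
Reagents that add atoms: none
Why: Phosphine-catalysed alkylation with gramine proceeds through 3-methyleneindolenine, to which the malonamate enol adds in a Michael fashion and stops at monoalkylation for steric reasons, the new acyclic stereocentre arising as a mixture of no consequence because it becomes the planar radical centre of step 6.

Step 6
Reactants: 9 benzyl 2-(1H-indol-3-ylmethyl)-3-[(2R)-2-(3-methylbut-2-en-1-yl)pyrrolidin-1-yl]-3-oxopropanoate
Product: 12 pentacyclic lactam benzyl ester (6S,7R,8aR), via malonyl radical 10 (not isolated), via tertiary radical 11 (not isolated)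
Conditions: Mn(OAc)3·2H2O (2.2 equiv), AcOH (0.01 M), 80 °C, Ar
Reagents that add atoms: none
Why: Mn(OAc)3 oxidises the enol of the β-amido ester to the electrophilic malonyl-type radical 10, which adds to the CH terminus of the electron-rich prenyl double bond, and the tertiary radical 11 so formed at the CMe2 carbon attacks the free indole C2 (directly, or by ipso attack at C3 and shift of the tertiary group in the acidic medium), after which a second equivalent of Mn(OAc)3 oxidises the indolinyl radical and loss of the C2 proton restores the indole. The closest known reaction type is the Mn(OAc)3-mediated oxidative radical polycyclisation of unsaturated 1,3-dicarbonyl compounds that terminates on an aromatic ring. The piperidinone closes in the 6-exo-trig mode (C6–C7 bond) and the cyclohexane closes by attack of the exocyclic tertiary radical on the C2 end of the indole C2=C3 bond (6-endo-trig mode, C2–CMe2 bond). C7 is controlled by the purchased C8a centre, because the pyrrolidine carbon is locked equatorial on the forming lactam and the CMe2 arm takes the equatorial position of a chair-like transition state, so that H7 and H8a become cis, an outcome that reversibility of the first closure would only reinforce. C6 is set in the same closure: in the planar radical the bulky sp3 indolylmethyl group should eclipse the small lactam oxygen while the flat ester lies on the side of N4 where the alkene arrives, so the ester turns axial and the indolylmethyl group equatorial and trans to the CMe2 arm, as the trans-fused cyclohexane requires. The step needs selectivity at C6, which rests on this size difference, and chemoselectivity for capture of 11 by C2 over its oxidation or attack on a second indole, which the absence of Cu(OAc)2 and high dilution should secure.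

Step 7
Reactants: 12 pentacyclic lactam benzyl ester
Product: 13 pentacyclic lactam carboxylic acid (6S,7R,8aR)
Conditions: H2 (1 atm), Pd/C, EtOAc, rt
Reagents that add atoms: none
Why: Hydrogenolysis of the benzyl ester frees the hindered carboxylic acid under neutral conditions that should leave the indole and the lactam untouched and avoid decarboxylation of the malonamic acid.

Step 8
Reactants: 13 pentacyclic lactam carboxylic acid
Product: 16 pentacyclic lactam tert-butyl carbamate (6S,7R,8aR), via acyl azide 14 (not isolated), via isocyanate 15 (not isolated)
Conditions: DPPA, Et3N, toluene, rt to 90 °C; then t-BuOH, CuCl (cat.), 60 °C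
Reagents that add atoms: diphenylphosphoryl azide, [N-]=[N+]=NP(=O)(Oc1ccccc1)Oc1ccccc1; tert-butanol, CC(C)(C)O
Why: Curtius rearrangement of the acyl azide migrates the quaternary C6 with retention of configuration, and the hindered isocyanate should be trapped by tert-butanol under CuCl catalysis to give the axial Boc carbamate.

Step 9
Reactants: 16 pentacyclic lactam tert-butyl carbamate
Product: 18 pentacyclic amine tert-butyl carbamate (6S,7R,8aR), via amine–borane adduct 17 (not isolated)
Conditions: BH3·SMe2, THF, 65 °C; then Pd/C (cat.), MeOH, 40 °C
Reagents that add atoms: none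
Why: Borane should reduce the tertiary lactam to the amine chemoselectively in the presence of the carbamate and the indole, and palladium-catalysed methanolysis cleaves the amine–borane adduct without acid, which spares the Boc group.

Step 10
Reactants: 18 pentacyclic amine tert-butyl carbamate
Product: 19 penicimutamide C
Conditions: TFA (1.0 equiv), PhI(OAc)2 (1.1 equiv), (CF3)2CHOH/CH2Cl2, −20 °C to 0 °C; then aq. NaHCO3
Reagents that add atoms: none
Why: In this dearomative oxidative cyclisation with trivalent iodine, PhI(OAc)2 activates the indole and the Boc carbonyl oxygen, held axial on C6 and 1,3 to C3, attacks C3 from the only face it can reach, so that the C3–O stereocentre is dictated by C6, the indolenine C2=N bond forms and the tert-butyl group leaves as isobutene, while protonation of N4 by one equivalent of TFA shields the tertiary amine from oxidation.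

**Compound list**

1 | tert-butyl (2R)-2-(hydroxymethyl)pyrrolidine-1-carboxylate (N-Boc-D-prolinol) | OC[C@H]1CCCN1C(=O)OC(C)(C)C | starting material
2 | tert-butyl (2R)-2-(iodomethyl)pyrrolidine-1-carboxylate | IC[C@H]1CCCN1C(=O)OC(C)(C)C | intermediate
3 | (2-methylprop-1-en-1-yl)magnesium bromide | CC(C)=C[Mg]Br | starting material
4 | tert-butyl (2R)-2-(3-methylbut-2-en-1-yl)pyrrolidine-1-carboxylate | CC(C)=CC[C@H]1CCCN1C(=O)OC(C)(C)C | intermediate
5 | (2R)-2-(3-methylbut-2-en-1-yl)pyrrolidine | CC(C)=CC[C@H]1CCCN1 | intermediate
6 | 3-(benzyloxy)-3-oxopropanoic acid (monobenzyl malonate) | OC(=O)CC(=O)OCc1ccccc1 | starting material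
7 | benzyl 3-[(2R)-2-(3-methylbut-2-en-1-yl)pyrrolidin-1-yl]-3-oxopropanoate | CC(C)=CC[C@H]1CCCN1C(=O)CC(=O)OCc1ccccc1 | intermediate
8 | gramine, 1-(1H-indol-3-yl)-N,N-dimethylmethanamine | CN(C)Cc1c[nH]c2ccccc12 | starting material
9 | benzyl 2-(1H-indol-3-ylmethyl)-3-[(2R)-2-(3-methylbut-2-en-1-yl)pyrrolidin-1-yl]-3-oxopropanoate, both epimers at the malonyl carbon | CC(C)=CC[C@H]1CCCN1C(=O)C(Cc1c[nH]c2ccccc12)C(=O)OCc1ccccc1 | intermediate
10 | malonyl radical of 9, radical centre at the carbon between the two carbonyl groups (formed in the flask in step 6) | CC(C)=CC[C@H]1CCCN1C(=O)[C](Cc1c[nH]c2ccccc12)C(=O)OCc1ccccc1 | intermediate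
11 | monocyclised tertiary radical: 5-oxoindolizidine with axial CO2Bn and equatorial indol-3-ylmethyl on C6 and the 2-propyl radical on C7, H7 and H8a cis (formed in the flask in step 6) | O=C1N2CCC[C@@H]2C[C@H]([C](C)C)[C@]1(Cc1c[nH]c2ccccc12)C(=O)OCc1ccccc1 | intermediate
12 | pentacyclic lactam benzyl ester (6S,7R,8aR): 5-oxoindolizidine whose C6–C7 bond is shared with a cyclohexane closed through C6–CH2–indole C3 and C7–CMe2–indole C2, trans ring fusion, axial CO2Bn on C6, H7 and H8a cis | CC1(C)c2[nH]c3ccccc3c2C[C@]2(C(=O)N4CCC[C@@H]4C[C@H]12)C(=O)OCc1ccccc1 | intermediate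
13 | pentacyclic lactam carboxylic acid (6S,7R,8aR), as 12 with CO2H on C6 | CC1(C)c2[nH]c3ccccc3c2C[C@]2(C(=O)N4CCC[C@@H]4C[C@H]12)C(=O)O | intermediate
14 | acyl azide of 13 (formed in the flask in step 8) | CC1(C)c2[nH]c3ccccc3c2C[C@]2(C(=O)N4CCC[C@@H]4C[C@H]12)C(=O)N=[N+]=[N-] | intermediate
15 | isocyanate on C6 (6S,7R,8aR), configuration retained (formed in the flask in step 8) | CC1(C)c2[nH]c3ccccc3c2C[C@]2(C(=O)N4CCC[C@@H]4C[C@H]12)N=C=O | intermediate
16 | pentacyclic lactam tert-butyl carbamate (6S,7R,8aR), axial NHBoc on C6 | CC1(C)c2[nH]c3ccccc3c2C[C@]2(C(=O)N4CCC[C@@H]4C[C@H]12)NC(=O)OC(C)(C)C | intermediate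
17 | N4–borane adduct of 18 (formed in the flask in step 9) | CC1(C)c2[nH]c3ccccc3c2C[C@]2(C[N+]4([BH3-])CCC[C@@H]4C[C@H]12)NC(=O)OC(C)(C)C | intermediate
18 | pentacyclic amine tert-butyl carbamate (6S,7R,8aR): as 16 with C5 reduced to CH2 | CC1(C)c2[nH]c3ccccc3c2C[C@]2(CN4CCC[C@@H]4C[C@H]12)NC(=O)OC(C)(C)C | intermediate
19 | penicimutamide C | CC1(C)C2=Nc3ccccc3[C@@]23C[C@]2(CN4CCC[C@@H]4C[C@H]12)NC(=O)O3 | target

**Step count and risks**

Total step count: 10. Longest linear sequence: 10 steps (from 1 to 19).

Steps most likely to fail:

Step 6. The bicyclisation may suffer from poor facial selectivity at C6 in the first ring closure, from radicals formed in the amide rotamer that cannot cyclise, or from oxidation of the tertiary radical before it reaches C2. The fallback separates the events and sets out from 7. Mn(OAc)3 with Cu(OAc)2 in AcOH should close the lactam alone and, by oxidative elimination, give benzyl (7S,8aR)-5-oxo-7-(prop-1-en-2-yl)octahydroindolizine-6-carboxylate F1. Alkylation of its enol with gramine 8 (n-Bu3P, MeCN, 80 °C) should place the indolylmethyl group anti to the neighbouring isopropenyl group and give benzyl (6S,7R,8aR)-6-(1H-indol-3-ylmethyl)-5-oxo-7-(prop-1-en-2-yl)octahydroindolizine-6-carboxylate F2. TFA in CH2Cl2 should then protonate the isopropenyl group and close the cyclohexane by Friedel–Crafts attack of indole C2 on the tertiary cation, which returns the route at 12.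

Step 10. The oxidative closure may be diverted by capture of C3 by acetate instead of the carbamate oxygen, by oxidation of the tertiary amine, or by premature loss of the Boc group. The fallback sets out from 18 and separates halogenation from C–O bond formation. t-BuOCl and Et3N in CH2Cl2 at −78 °C should chlorinate C3 from the face opposite the axial carbamate to give the 3-chloro-3H-indole F3. AgOTf in CH2Cl2 should then ionise the C–Cl bond so that the Boc carbonyl oxygen displaces chloride with inversion and loses isobutene, which arrives at 19.

Step 9. The reduction may stall at the hindered lactam next to the quaternary carbon, or the hydride may attack the carbamate. The fallback sets out from 16: Lawesson's reagent in toluene at 80 °C should give the thiolactam F4, and Raney Ni in EtOH should desulfurise it to the amine, which returns the route at 18.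

**Further compounds**

F1 | step 6 | benzyl (7S,8aR)-5-oxo-7-(prop-1-en-2-yl)octahydroindolizine-6-carboxylate | O=C1N2CCC[C@@H]2C[C@H](C(C)=C)C1C(=O)OCc1ccccc1
F2 | step 6 | benzyl (6S,7R,8aR)-6-(1H-indol-3-ylmethyl)-5-oxo-7-(prop-1-en-2-yl)octahydroindolizine-6-carboxylate | O=C1N2CCC[C@@H]2C[C@H](C(C)=C)[C@]1(Cc1c[nH]c2ccccc12)C(=O)OCc1ccccc1
F3 | step 10 | (3R)-3-chloro-3H-indole derived from 18, chlorine anti to the NHBoc group | CC1(C)C2=Nc3ccccc3[C@]2(Cl)C[C@]2(CN4CCC[C@@H]4C[C@H]12)NC(=O)OC(C)(C)C
F4 | step 9 | thiolactam of 16 (C5=S) | CC1(C)c2[nH]c3ccccc3c2C[C@]2(C(=S)N4CCC[C@@H]4C[C@H]12)NC(=O)OC(C)(C)C
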